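## Structural features

Compound 19 is an achiral macrocyclic bis(bibenzyl): four benzene rings (A to D) are joined into one 19-membered ring by two CH2CH2 bridges (ring A to ring D, ring B to ring C) and two diaryl ether oxygens (ring A to ring B, ring C to ring D). Ring A is 1,2,4-trisubstituted, with its methoxy group ortho to the ether oxygen and para to its bridge. Ring B is a para-phenylene and ring D a meta-phenylene, while ring C carries the only free hydroxyl, ortho to the oxygen that leads to ring D and para to its bridge. There are no stereocentres, so no neighbouring stereocentres have to be related. The only geometric element on the way is a stilbene double bond that is saturated at once. The sensitive parts are the electron-rich free phenol and the aryl ethers (oxidants, strong Lewis acids, electrophiles) and the benzylic CH2 groups. The real difficulty is threefold: neither diaryl ether is activated by the substituents of the target, rings A and C each carry two adjacent oxygens that must be told apart, and the 19-membered ring must close faster than chains grow. The key step uses the free C–H ortho to the oxygen-bearing carbon of ring B: a nitro group placed there, with fluorine on the oxygen-bearing carbon, lets the ring A oxygen (the one ortho to OMe) close the ring by nucleophilic aromatic substitution, after which the nitro group is exchanged for hydrogen.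

## Logic of the disconnections

19 from 18: the O–H of ring C is traced back to an O–CH2Ph bond. Ring C must be masked so that ring A holds the only phenoxide during ring closure, and a benzyl ether leaves at the very end under neutral hydrogenolysis. The forward step must come after all nitrogen chemistry and must spare the diaryl ethers, which it does.

18 from 16 (through 17), and 16 from 15: the C–H of ring B ortho to the ether oxygen is traced back to C–NH2 and then C–NO2. This turns an unactivated diaryl ether into the product of an activated substitution. The forward steps need a nitro reduction that keeps the benzyl ether (dissolving metal, not H2 over Pd) and a hydrodediazoniation run while ring C is still benzylated.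

15 from 14: the bond between the ring A oxygen and the ring B carbon is cut, which opens the 19-membered ring. Of the four links of the macrocycle, this is the one that can be activated tracelessly and closed with mild base at room temperature. The precursor is an open chain with one nucleophile and one electrophilic carbon. The forward step needs high dilution, a blocked ring C hydroxyl, and a ring A phenol that is set free only at this point.

14 from 13: the O–CH2OCH3 bond on ring A is cut. A free ring A phenoxide cannot coexist with the fluoronitroarene in any basic step, so the phenol is released under acid directly before the closure. The acetal is orthogonal to the benzyl ether and inert to ylides, bases, copper and boranes. The forward step must leave the benzyl ether and the C–F bond alone.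

13 from 10 and 11 (through 12): the bond between the ring B ring carbon and the adjacent CH2 of the B–C bridge is cut. The bridge is thereby made directly in its saturated form, so no stilbene has to be reduced beside a nitro group and an activated C–F bond. Sulfonyl hydrazide sources of diimide would offer nitrogen nucleophiles to that fluoride, and catalytic hydrogenation would threaten the nitro and benzyl groups. The cut also removes the alcohol, halide and phosphonium stages of an olefination route, and ring B arrives as a simple bromide. The forward coupling needs a base too weakly nucleophilic to displace fluoride and a catalyst that inserts only into C–Br.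

10 from 9: the vinyl C=C is traced back to C=O, a one-carbon extension. This leaves a single aldehyde as the handle of ring C, and the forward olefination is undemanding.

9 from 6 and 8: the bond between the ring D carbon and the oxygen of the C–O–D ether is cut. Neither ring is activated, so a copper-catalysed arylation is required. Ring D is brought in with its bridge to ring A already saturated, so the coupled product holds only one formyl group. A dialdehyde with two formyl groups that cannot be distinguished is thus avoided. The forward step must tolerate an ortho-alkoxy phenol, an unactivated bromide and the aldehyde.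

8 from 7: the O–CH2Ph bond on the 4-oxygen is cut. The hydroxyl para to the formyl group is the more acidic, so a weak base should alkylate it alone. The forward step needs mono-selectivity.

6 from 5, and 5 from 2 and 3 (through 4): the central C–C bond of the A–D bridge is cut, in the form of a C=C bond. Both halves are simple benzylic one-carbon units, and the aryl bromide survives olefination. This is done before any nitro group exists, so diimide is safe here. The reduction must keep the C–Br bond, which rules out H2 over Pd.

2 from 1: the O–CH2OCH3 bond is cut, the protection of the ring A phenol.

## Other disconnections considered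

Alternative 1: The cut is the bond between ring C (carbon para to the hydroxyl) and the neighbouring bridge carbon, taken at the ketone oxidation level. The forward key step would treat macrolactone A1 with CF3SO3H so that the acyl group moves from the ring C oxygen to the para carbon (para-Fries transposition), giving ketone A2. A deoxygenation of the C=O group would then give 19.
- In its favour: the lactone and the ketone rings are both 19-membered, so no strain is added. The ring C hydroxyl is released by the step itself and needs no protecting group. Only one operation separates A2 from 19, against three from 15; on this point the alternative is the better plan.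
- Against it: the acylium can attack several activated positions (ring A para to its aryloxy group, ring D ortho and para to its oxygen). An arylacetyl cation can lose CO to a well-stabilised benzyl cation. Acyl transfer between molecules would give oligomers. A1 itself needs a macrolactonization onto a weakly nucleophilic phenol, so two large-ring events are required, and the A–O–B ether still has to be made by other means.
- Comparison: the two plans are equal in the ring size they form. On mechanism the chosen closure has one defined nucleophile and one defined electrophilic carbon, whereas the Fries step relies on positional selectivity among four electron-rich rings. On step economy the shorter end game of the alternative is likely offset by the extra macrocyclization and the separate ether synthesis.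

Alternative 2: The cut is the bond between a ring C carbon and the oxygen of the C–O–D ether. The forward key step would oxidize seco bis-phenol A3 with Tl(NO3)3 in methanol, so that the ring D hydroxyl adds to a bromine-bearing ortho carbon of ring C. Zinc reduction of the dienone would then give macrocycle A4, and hydrogenolysis of one C–Br and three C–Cl bonds would give 19.
- In its favour: the ring C phenol stays free throughout, and one operation leads from A4 to 19, which is better than the three steps after 15. It is equal to the chosen plan in closing the ring by a diaryl ether bond and in relying on temporary substituents (halogens there, nitro here).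
- Against it: four halogens must be placed regioselectively on rings C and D. The oxidant is a toxic heavy-metal salt used in stoichiometric amount. The electron-rich ring A may itself be oxidized, nitrated or thallated. Oxidative couplings of this class tend to give side products from C–C coupling and solvent capture. The A–O–B ether still needs its own synthesis.
- Comparison: structurally both plans programme one ring for attack. Mechanistically the addition–elimination at a nitro-activated C–F bond is more predictable than a two-electron phenol oxidation in a molecule with four electron-rich rings. In step count the halogenations roughly cancel the shorter end game.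

Alternative 3: The cut removes two C–C bonds of ring B, which is dissolved into an alkyne and a 2-pyrone. The forward key step would heat seco ynol ether A5 at high dilution; cycloaddition across C3 and C6 of the pyrone and loss of CO2 would give macrocycle A6. Cleavage of the isopropyl ether with BCl3 would then give 19.
- In its favour: two C–C bonds and an aromatic ring form in the ring-closing event. The regiochemistry is electronically matched (the nucleophilic terminal alkyne carbon bonds to C6, giving the para pattern). Loss of CO2 makes the step irreversible. No activating group has to be erased, so one step follows the key step instead of three; on these points the alternative is the better plan.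
- Against it: the aryl ethynyl ether is labile to water and acid, and its usual preparation with alkyllithium reagents is incompatible with a pyrone already in place. The 5-alkyl-2-pyrone must be built on the ring C chain. Pairs of this kind need high temperature. A bridged bicyclic transition state inside a 19-membered ring has a high entropic cost and invites oligomers.
- Comparison: both plans close the macrocycle at ring B and both draw regiocontrol from intrinsic polarity, so they are equal there. The chosen plan buys ring B and closes at room temperature. The alternative gains bond-forming power but needs a longer and less robust preparation of its precursor, so its overall step count is likely higher.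

Key step: step 9

Remarks on the chemistry:
- Compounds 3 and 11 are treated as purchasable building blocks.
- Compound 5 is carried as an E/Z mixture, so its SMILES is written without alkene geometry; both isomers give 6.
- Compounds 14 and 15 map atom for atom onto 19 (ring size 19, ring A oxygen ortho to OMe, nitro ortho to the new ether oxygen), so their structures are used unchanged. The design changes concern only how 14 is reached: a temporary methoxymethyl group on ring A and a B–C bridge made saturated by cross-coupling.

## Route

Step 1
Reactants: 1 isovanillin (3-hydroxy-4-methoxybenzaldehyde)
Product: 2 4-methoxy-3-(methoxymethoxy)benzaldehyde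
Conditions: MOMCl, K2CO3, acetone, 0 °C to rt
Reagents that add atoms: chloromethyl methyl ether, COCCl
Why: Williamson-type O-alkylation of the phenoxide by the reactive α-chloro ether; the aldehyde is inert to K2CO3. The acetal resists ylides, hot base, copper catalysis and boranes, and later leaves under acid that spares the benzyl ether and the C–F bond.

Step 2
Reactants: 2 4-methoxy-3-(methoxymethoxy)benzaldehyde; 3 (3-bromobenzyl)triphenylphosphonium bromide
Product: 5 1-bromo-3-[2-(4-methoxy-3-(methoxymethoxy)phenyl)ethenyl]benzene (E/Z mixture), via phosphonium ylide 4 (not isolated)
Conditions: KOtBu, THF, 0 °C to rt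
Reagents that add atoms: none
Why: Wittig olefination of a non-enolizable aryl aldehyde with a semi-stabilized benzylic ylide; the aryl bromide is inert to KOtBu at this temperature. The alkene geometry is irrelevant because the next step saturates the double bond.

Step 3
Reactants: 5 1-bromo-3-[2-(4-methoxy-3-(methoxymethoxy)phenyl)ethenyl]benzene (E/Z mixture)
Product: 6 1-bromo-3-[2-(4-methoxy-3-(methoxymethoxy)phenyl)ethyl]benzene
Conditions: TsNHNH2, NaOAc, DME/H2O, reflux
Reagents that add atoms: none
Why: Diimide reduction: diimide formed by fragmentation of the sulfonyl hydrazide delivers H2 to the C=C bond in a concerted syn transfer. It does not insert into C–Br, and the acetate buffer protects the acetal; no stereocentre arises.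

Step 4
Reactants: 7 3,4-dihydroxybenzaldehyde
Product: 8 4-(benzyloxy)-3-hydroxybenzaldehyde
Conditions: BnBr (1 equiv), NaHCO3, NaI (cat.), DMF, 40 °C
Reagents that add atoms: benzyl bromide, BrCc1ccccc1
Why: Regioselective Williamson etherification: the hydroxyl para to the formyl group is the more acidic and is the one ionized by the weak base, so monobenzylation at that oxygen should dominate.

Step 5
Reactants: 6 1-bromo-3-[2-(4-methoxy-3-(methoxymethoxy)phenyl)ethyl]benzene; 8 4-(benzyloxy)-3-hydroxybenzaldehyde
Product: 9 4-(benzyloxy)-3-{3-[2-(4-methoxy-3-(methoxymethoxy)phenyl)ethyl]phenoxy}benzaldehyde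
Conditions: CuI (10 mol %), picolinic acid (20 mol %), K3PO4, DMSO, 90 °C
Reagents that add atoms: none
Why: Ullmann-type copper-catalysed C–O coupling of an aryl bromide with a phenoxide, using a picolinate ligand suited to ortho-substituted phenols. Only one formyl group is present, so no differentiation problem follows, and the acetal, benzyl and methyl ethers are inert.

Step 6
Reactants: 9 4-(benzyloxy)-3-{3-[2-(4-methoxy-3-(methoxymethoxy)phenyl)ethyl]phenoxy}benzaldehyde
Product: 10 1-(benzyloxy)-4-ethenyl-2-{3-[2-(4-methoxy-3-(methoxymethoxy)phenyl)ethyl]phenoxy}benzene
Conditions: Ph3PCH3Br, KOtBu, THF, 0 °C to rt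
Reagents that add atoms: methyltriphenylphosphonium bromide, C[P+](c1ccccc1)(c1ccccc1)c1ccccc1.[Br-]
Why: Wittig methylenation with the non-stabilized ylide, which is fast with aryl aldehydes and leaves all ethers untouched.

Step 7
Reactants: 10 1-(benzyloxy)-4-ethenyl-2-{3-[2-(4-methoxy-3-(methoxymethoxy)phenyl)ethyl]phenoxy}benzene; 11 4-bromo-1-fluoro-2-nitrobenzene
Product: 13 1-(benzyloxy)-4-[2-(4-fluoro-3-nitrophenyl)ethyl]-2-{3-[2-(4-methoxy-3-(methoxymethoxy)phenyl)ethyl]phenoxy}benzene, via B-alkyl-9-BBN borane 12 (not isolated)
Conditions: 9-BBN, THF, 0 °C to rt; then 11, PdCl2(dppf) (3 mol %), powdered K3PO4, DMF/THF, 50 °C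
Reagents that add atoms: none
Why: Anti-Markovnikov hydroboration puts boron on the terminal carbon, and a B-alkyl Suzuki–Miyaura coupling follows: zerovalent palladium inserts into C–Br only, and the dppf ligand favours reductive elimination over β-hydride elimination. The bridge is formed saturated, so no alkene has to be reduced beside the nitro group. Powdered phosphate is chosen as a weakly nucleophilic base so that the activated fluoride is not displaced.

Step 8
Reactants: 13 1-(benzyloxy)-4-[2-(4-fluoro-3-nitrophenyl)ethyl]-2-{3-[2-(4-methoxy-3-(methoxymethoxy)phenyl)ethyl]phenoxy}benzene
Product: 14 5-[2-(3-{2-(benzyloxy)-5-[2-(4-fluoro-3-nitrophenyl)ethyl]phenoxy}phenyl)ethyl]-2-methoxyphenol (seco fluoronitroarene phenol)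
Conditions: conc. HCl (cat.), MeOH/THF, 50 °C
Reagents that add atoms: none
Why: Acid-catalysed acetal exchange (methanolysis of the methoxymethyl ether) frees the ring A phenol. The aryl benzyl ether, the nitro group and the C–F bond are stable to dilute methanolic HCl, and without base the phenol does not attack the fluoroarene.

Step 9
Reactants: 14 5-[2-(3-{2-(benzyloxy)-5-[2-(4-fluoro-3-nitrophenyl)ethyl]phenoxy}phenyl)ethyl]-2-methoxyphenol
Product: 15 nitro-substituted O-benzyl macrocycle (19-membered ring; ring B carries NO2 ortho to the new ether oxygen; ring C carries OCH2Ph)
Conditions: K2CO3 (4 equiv), DMF (0.005 M, slow addition of 14), rt, Ar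
Reagents that add atoms: none
Why: Intramolecular nucleophilic aromatic substitution: K2CO3 ionizes the ring A phenol, the phenoxide oxygen adds to the fluorine-bearing carbon of ring B to give a Meisenheimer complex whose charge is taken up by the ortho nitro group, and loss of fluoride restores the arene. The closest known reaction type is the macro-etherification of ortho-nitro fluoroarenes by phenoxides used for macrocyclic diaryl ethers. The single new bond, ring A oxygen to ring B carbon, closes the 19-membered ring end to end, by addition to an sp2 carbon followed by elimination. No stereocentre is created, and any slowly interconverting conformers caused by the nitro group converge once it is removed. Chemoselectivity is secured by the substrate: ring A holds the only free hydroxyl because ring C is benzylated, and the C–F carbon of ring B is the only electrophilic arene position. Fluoride ortho to nitro is reactive enough for room temperature, which keeps the benzyl ether and the bridges untouched. Ring closure is favoured over chain growth by high dilution and slow addition.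

Step 10
Reactants: 15 nitro-substituted O-benzyl macrocycle
Product: 16 amino-substituted O-benzyl macrocycle (NH2 in place of NO2 on ring B)
Conditions: Fe powder, NH4Cl, EtOH/THF/H2O, 80 °C
Reagents that add atoms: none
Why: Béchamp-type dissolving-metal reduction of the nitroarene by stepwise electron and proton transfer. Unlike H2 over Pd it leaves the benzyl ether in place, so ring C stays masked for the diazotization.

Step 11
Reactants: 16 amino-substituted O-benzyl macrocycle
Product: 18 O-benzyl macrocycle (ring B unsubstituted para-phenylene), via arenediazonium chloride 17 (not isolated)
Conditions: NaNO2, aq HCl, THF, 0 °C; then H3PO2 (50 % aq), 0 °C to rt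
Reagents that add atoms: none
Why: Diazotization followed by hydrodediazoniation: hypophosphorous acid donates a hydrogen atom to the aryl radical in a chain process, so N2 is replaced by H. Ring C is still benzylated, so no phenol is open to C-nitrosation or azo coupling, and the efficient hydrogen donor should outpace attack of the aryl radical on ring A.

Step 12
Reactants: 18 O-benzyl macrocycle
Product: 19 target CNP0132125.0 (free ring C phenol)
Conditions: H2 (1 atm), 10 % Pd/C, EtOAc/MeOH, rt
Reagents that add atoms: none
Why: Heterogeneous hydrogenolysis of the benzylic C–O bond; diaryl ethers, the methyl ether and the saturated bridges are inert, and the product is the target.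

## Compound list

1 | isovanillin (3-hydroxy-4-methoxybenzaldehyde) | COc1ccc(C=O)cc1O | starting material
2 | 4-methoxy-3-(methoxymethoxy)benzaldehyde | COCOc1cc(C=O)ccc1OC | intermediate
3 | (3-bromobenzyl)triphenylphosphonium bromide | Brc1cccc(C[P+](c2ccccc2)(c2ccccc2)c2ccccc2)c1.[Br-] | starting material
4 | (3-bromobenzylidene)triphenylphosphorane | Brc1cccc(C=P(c2ccccc2)(c2ccccc2)c2ccccc2)c1 | intermediate (not isolated)
5 | 1-bromo-3-[2-(4-methoxy-3-(methoxymethoxy)phenyl)ethenyl]benzene, E/Z mixture | COCOc1cc(C=Cc2cccc(Br)c2)ccc1OC | intermediate
6 | 1-bromo-3-[2-(4-methoxy-3-(methoxymethoxy)phenyl)ethyl]benzene | COCOc1cc(CCc2cccc(Br)c2)ccc1OC | intermediate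
7 | 3,4-dihydroxybenzaldehyde | O=Cc1ccc(O)c(O)c1 | starting material
8 | 4-(benzyloxy)-3-hydroxybenzaldehyde | O=Cc1ccc(OCc2ccccc2)c(O)c1 | intermediate
9 | 4-(benzyloxy)-3-{3-[2-(4-methoxy-3-(methoxymethoxy)phenyl)ethyl]phenoxy}benzaldehyde | COCOc1cc(CCc2cccc(Oc3cc(C=O)ccc3OCc3ccccc3)c2)ccc1OC | intermediate
10 | 1-(benzyloxy)-4-ethenyl-2-{3-[2-(4-methoxy-3-(methoxymethoxy)phenyl)ethyl]phenoxy}benzene | COCOc1cc(CCc2cccc(Oc3cc(C=C)ccc3OCc3ccccc3)c2)ccc1OC | intermediate
11 | 4-bromo-1-fluoro-2-nitrobenzene | O=[N+]([O-])c1cc(Br)ccc1F | starting material
12 | B-alkyl-9-BBN borane from 10 (boron on the terminal carbon of the former vinyl group) | COCOc1cc(CCc2cccc(Oc3cc(CCB4C5CCCC4CCC5)ccc3OCc3ccccc3)c2)ccc1OC | intermediate (not isolated)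
13 | 1-(benzyloxy)-4-[2-(4-fluoro-3-nitrophenyl)ethyl]-2-{3-[2-(4-methoxy-3-(methoxymethoxy)phenyl)ethyl]phenoxy}benzene | COCOc1cc(CCc2cccc(Oc3cc(CCc4ccc(F)c([N+](=O)[O-])c4)ccc3OCc3ccccc3)c2)ccc1OC | intermediate
14 | 5-[2-(3-{2-(benzyloxy)-5-[2-(4-fluoro-3-nitrophenyl)ethyl]phenoxy}phenyl)ethyl]-2-methoxyphenol (seco fluoronitroarene phenol) | COc1ccc(CCc2cccc(Oc3cc(CCc4ccc(F)c([N+](=O)[O-])c4)ccc3OCc3ccccc3)c2)cc1O | intermediate
15 | nitro-substituted O-benzyl macrocycle | COc1ccc2cc1Oc1ccc(cc1[N+](=O)[O-])CCc1ccc(OCc3ccccc3)c(c1)Oc1cccc(c1)CC2 | intermediate
16 | amino-substituted O-benzyl macrocycle | COc1ccc2cc1Oc1ccc(cc1N)CCc1ccc(OCc3ccccc3)c(c1)Oc1cccc(c1)CC2 | intermediate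
17 | arenediazonium chloride of 16 | COc1ccc2cc1Oc1ccc(cc1[N+]#N)CCc1ccc(OCc3ccccc3)c(c1)Oc1cccc(c1)CC2.[Cl-] | intermediate (not isolated)
18 | O-benzyl macrocycle | COc1ccc2cc1Oc1ccc(cc1)CCc1ccc(OCc3ccccc3)c(c1)Oc1cccc(c1)CC2 | intermediate
19 | CNP0132125.0 | COc1ccc2cc1Oc1ccc(cc1)CCc1ccc(O)c(c1)Oc1cccc(c1)CC2 | target

## Step count and least certain steps

Total: 12 steps. Longest linear sequence: 11 steps (steps 1, 2, 3 and 5 to 12, from 1); step 4 is a one-step side branch.

Step 9 (key step). The most likely failure is substitution between molecules outrunning ring closure, so that chains grow. A second risk is that a slow closure on the only moderately activated para-alkyl fluoronitroarene leaves time for loss of fluoride to adventitious water or amine. The fallback moves the ring closure to a C–C bond. It sets out from 9 and comes back at 15. Acidic methanolysis of the acetal of 9 gives the hydroxy aldehyde F1. Methylenation with excess Ph3P=CH2 gives the hydroxy styrene F2. Intermolecular substitution of F2 on 11 (K2CO3, DMF, rt) gives the bromo nitro diaryl ether F3. Hydroboration with 9-BBN gives the borane F4, which closes the ring by an intramolecular B-alkyl Suzuki–Miyaura coupling (PdCl2(dppf), K3PO4, high dilution) to 15. The sensitive fluoride is consumed early in an easy bimolecular step.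

Step 7. The main risk is displacement of the activated fluoride by the base or by hydroxide during the coupling. With a weak, poorly soluble base the opposite risk is slow transmetalation, which would allow β-hydride elimination or protodeboronation. The fallback builds the bridge by olefination and homogeneous hydrogenation. It sets out from 9 and comes back at 13, replacing steps 6 and 7. NaBH4 reduces 9 to the benzylic alcohol F5. CBr4 and PPh3 give the bromide F6, and PPh3 in toluene gives the phosphonium bromide F7. F7 is deprotonated with K2CO3 and 18-crown-6 in CH2Cl2 in the presence of 4-fluoro-3-nitrobenzaldehyde F8 to give the stilbene F9 as an E/Z mixture. Hydrogenation with RhCl(PPh3)3 in benzene/EtOH saturates the alkene without touching the nitro group, the fluoride or the benzyl ether, and gives 13.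

Step 5. The risk is slow coupling of an unactivated aryl bromide with an ortho-substituted, formyl-bearing phenol, with hydrodebromination and base-induced degradation of the aldehyde on long heating. The fallback is an oxidative coupling at room temperature. It sets out from 6 and comes back at 9. Bromine–lithium exchange (n-BuLi, THF, −78 °C), trapping with B(OMe)3 and mild aqueous work-up give the boronic acid F10. Chan–Lam coupling of F10 with 8 (Cu(OAc)2, pyridine, 4 Å sieves, CH2Cl2, air, rt) gives 9.

Step 11. The risk is diversion of the diazonium ion or the derived aryl radical: capture of water to give a phenol, or ring closure onto the neighbouring ring A to give a dibenzofuran. The fallback sets out from 16 and comes back at 19, skipping 18. Sandmeyer-type bromination (tBuONO, CuBr2, MeCN, 0 °C to rt), in which halogen transfer from copper is very fast, gives the bromo macrocycle F11. Hydrogenolysis (H2, Pd/C, NaOAc, EtOAc/MeOH) then removes the bromine and the benzyl group together to give 19. Any stray ring bromination would be erased in the same operation.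

## Further compounds

F1 | step 9 | 4-(benzyloxy)-3-{3-[2-(3-hydroxy-4-methoxyphenyl)ethyl]phenoxy}benzaldehyde | COc1ccc(CCc2cccc(Oc3cc(C=O)ccc3OCc3ccccc3)c2)cc1O
F2 | step 9 | 5-[2-(3-{2-(benzyloxy)-5-ethenylphenoxy}phenyl)ethyl]-2-methoxyphenol | COc1ccc(CCc2cccc(Oc3cc(C=C)ccc3OCc3ccccc3)c2)cc1O
F3 | step 9 | 4-bromo-2-nitrophenyl ether of F2 (ring A oxygen bonded to ring B) | COc1ccc(CCc2cccc(Oc3cc(C=C)ccc3OCc3ccccc3)c2)cc1Oc1ccc(Br)cc1[N+](=O)[O-]
F4 | step 9 | B-alkyl-9-BBN borane from F3 | COc1ccc(CCc2cccc(Oc3cc(CCB4C5CCCC4CCC5)ccc3OCc3ccccc3)c2)cc1Oc1ccc(Br)cc1[N+](=O)[O-]
F5 | step 7 | [4-(benzyloxy)-3-{3-[2-(4-methoxy-3-(methoxymethoxy)phenyl)ethyl]phenoxy}phenyl]methanol | COCOc1cc(CCc2cccc(Oc3cc(CO)ccc3OCc3ccccc3)c2)ccc1OC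
F6 | step 7 | benzylic bromide from F5 | COCOc1cc(CCc2cccc(Oc3cc(CBr)ccc3OCc3ccccc3)c2)ccc1OC
F7 | step 7 | triphenylphosphonium bromide from F6 | COCOc1cc(CCc2cccc(Oc3cc(C[P+](c4ccccc4)(c4ccccc4)c4ccccc4)ccc3OCc3ccccc3)c2)ccc1OC.[Br-]
F8 | step 7 | 4-fluoro-3-nitrobenzaldehyde (purchased) | O=Cc1ccc(F)c([N+](=O)[O-])c1
F9 | step 7 | stilbene from F7 and F8, E/Z mixture | COCOc1cc(CCc2cccc(Oc3cc(C=Cc4ccc(F)c([N+](=O)[O-])c4)ccc3OCc3ccccc3)c2)ccc1OC
F10 | step 5 | 3-[2-(4-methoxy-3-(methoxymethoxy)phenyl)ethyl]phenylboronic acid | COCOc1cc(CCc2cccc(B(O)O)c2)ccc1OC
F11 | step 11 | bromo-substituted O-benzyl macrocycle (Br in place of NH2 on ring B) | COc1ccc2cc1Oc1ccc(cc1Br)CCc1ccc(OCc3ccccc3)c(c1)Oc1cccc(c1)CC2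
A1 | alternative 1 | 19-membered macrolactone (ring B arylacetate of the ring C phenol) | COc1ccc2cc1Oc1ccc(cc1)CC(=O)Oc1ccccc1Oc1cccc(c1)CC2
A2 | alternative 1 | macrocyclic 4-hydroxydeoxybenzoin | COc1ccc2cc1Oc1ccc(cc1)CC(=O)c1ccc(O)c(c1)Oc1cccc(c1)CC2
A3 | alternative 2 | seco bis-phenol (ring C 2,6-dibromophenol, ring D 2,4,6-trichlorophenol) | COc1ccc(CCc2c(Cl)cc(Cl)c(O)c2Cl)cc1Oc1ccc(CCc2cc(Br)c(O)c(Br)c2)cc1
A4 | alternative 2 | bromo trichloro macrocycle with free ring C phenol | COc1ccc2cc1Oc1ccc(cc1)CCc1cc(Br)c(O)c(c1)Oc1c(Cl)cc(Cl)c(c1Cl)CC2
A5 | alternative 3 | seco aryl ethynyl ether with 5-alkyl-2-pyrone (ring C O-isopropyl) | COc1ccc(CCc2cccc(Oc3cc(CCc4ccc(=O)oc4)ccc3OC(C)C)c2)cc1OC#C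
A6 | alternative 3 | O-isopropyl macrocycle | COc1ccc2cc1Oc1ccc(cc1)CCc1ccc(OC(C)C)c(c1)Oc1cccc(c1)CC2
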